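Ring A (C1–C5, C10; labdane numbering) holds the gem-dimethyl carbon C4 beside C5 and a CH2 (C1) beside the methyl-bearing C10, with C6 oxygenated: a six-membered ring flanked by a latent C6 carbonyl, the retron of a Diels–Alder reaction. One enantioselective [4+2] cycloaddition of 4-methylpenta-1,3-diene (C1–C4, C18, C19) with 2,6-dimethyl-1,4-benzoquinone (all of ring B, C17, C20) closes ring A by forming C1–C10 and C4–C5 and sets the C10 quaternary centre. Both precursors are flat and achiral. The C9 carbonyl then becomes an enol triflate that takes the chiral C11–C16 chain; the C6 carbonyl drives the C8 hydroxylation and ends as the 6β-acetate.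

Key step: step 1

Remark: labdane numbering is used throughout (ring A = C1–C5 and C10; ring B = C5–C10; chain C11–C16; C17 on C8; C18 and C19 on C4; C20 on C10); α is the face opposite the C10 methyl.

Assumption: the facial sense of step 1 is taken from the α-C–H···O binding model of protonated oxazaborolidines with quinones, which leads to the (8aS) adduct with the catalyst made from (R)-diphenylprolinol; if the sense is the opposite, the antipodal catalyst is used and nothing else changes.

Step 1
Reactants: 1 2,6-dimethyl-1,4-benzoquinone; 2 4-methylpenta-1,3-diene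
Product: 3 (4aR,8aS)-2,5,5,8a-tetramethyl-4a,5,8,8a-tetrahydronaphthalene-1,4-dione
Conditions: (R)-3,3-diphenyl-1-(2-methylphenyl)tetrahydro-1H,3H-pyrrolo[1,2-c][1,3,2]oxazaborole (20 mol%), HNTf2 (20 mol%), 2 (5 equiv), CH2Cl2, −78 → −20 °C
Reagents that add atoms: none
Why: The protonated oxazaborolidine should bind the less hindered, more basic C6 carbonyl (flanked by two CH groups) with the usual contact to the α-hydrogen on C5, so that C5=C10 becomes a polarised dienophile whose β-carbon C10 is attacked by C1, the unsubstituted and most nucleophilic diene terminus, in an asynchronous Lewis-acid-catalysed normal-demand Diels–Alder reaction (closest known type: oxazaborolidinium-catalysed enantioselective Diels–Alder additions to quinones). Ring A is closed in the [4+2] cycloaddition mode, suprafacial on both partners, with C1–C10 bonding ahead of C4–C5. C10 and C5 are formed cis because both bonds are made on one face of the ring alkene, the absolute sense (8aS) comes from the catalyst, which shields one of the two enantiotopic quinone faces, and C5 is inverted to the trans fusion later by enolisation (step 7). The step needs regioselectivity (C1 to C10, CMe2 to C5), which the catalyst-bound C6 carbonyl and the two donor methyls on C4 together secure. It also needs cycloaddition to outrun acid-induced oligomerisation of the diene, for which low temperature and excess diene are used. No endo/exo question arises because C1 is unsubstituted and C4 carries two identical methyls.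

Step 2
Reactants: 3 (4aR,8aS)-2,5,5,8a-tetramethyl-4a,5,8,8a-tetrahydronaphthalene-1,4-dione
Product: 5 (4aR,8aS)-2,5,5,8a-tetramethyl-4-oxo-3,4,4a,5,8,8a-hexahydronaphthalen-1-yl trifluoromethanesulfonate, via C9 lithium enolate 4 (not isolated)
Conditions: LiBH(s-Bu)3 (1.05 equiv), THF, −78 °C; then N-(5-chloropyridin-2-yl)bis(trifluoromethanesulfonimide), −78 → 0 °C
Reagents that add atoms: N-(5-chloropyridin-2-yl)bis(trifluoromethanesulfonimide), FC(F)(F)S(=O)(=O)N(c1ccc(Cl)cn1)S(=O)(=O)C(F)(F)F
Why: Conjugate hydride addition of the bulky borohydride to the enedione should go to the unsubstituted C7 (β to the C9 carbonyl) and not to the methyl-bearing C8, which gives the tetrasubstituted C8=C9 enolate regiospecifically; it is O-triflated cold before proton transfer can move it (conjugate reduction with enolate trapping), and no stereocentre is formed.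

Step 3
Reactants: 6 (R)-5-methoxy-3-methyl-5-oxopentanoic acid (methyl hydrogen (R)-3-methylglutarate)
Product: 8 (S)-4-methyloxan-2-one, via (S)-5-hydroxy-3-methylpentanoic acid 7 (not isolated)
Conditions: LiBHEt3 (3.2 equiv), THF, 0 °C → rt; then 2 M HCl, rt
Reagents that add atoms: none
Why: The borohydride first converts the acid into the inert carboxylate and then reduces only the methyl ester, and acidification lactonises the hydroxy acid (chemoselective ester reduction, lactonisation); the stereocentre is untouched and its descriptor changes only through the ranking rules.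

Step 4
Reactants: 8 (S)-4-methyloxan-2-one
Product: 10 methyl (R)-5-iodo-3-methylpentanoate, via trimethylsilyl (R)-5-iodo-3-methylpentanoate 9 (not isolated)
Conditions: Me3SiCl, NaI, MeCN, 60 °C; then MeOH, rt
Reagents that add atoms: sodium iodide, [Na+].[I-]; methanol, CO
Why: Iodotrimethylsilane formed in the flask should open the lactone by SN2 attack of iodide on the O–CH2 carbon, and the acidic methanol converts the silyl ester into the methyl ester (silyl iodide cleavage of a lactone, esterification); the remote stereocentre is untouched.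

Step 5
Reactants: 10 methyl (R)-5-iodo-3-methylpentanoate; 5 (4aR,8aS)-2,5,5,8a-tetramethyl-4-oxo-3,4,4a,5,8,8a-hexahydronaphthalen-1-yl trifluoromethanesulfonate
Product: 12 methyl (13S)-6-oxo-5β-labda-2,8-dien-15-oate, via alkylzinc iodide 11 (not isolated)
Conditions: Zn dust, LiCl, THF, 40 °C; then 5, Pd(OAc)2 (5 mol%), 2-dicyclohexylphosphino-2',6'-dimethoxybiphenyl (10 mol%), THF/NMP, 50 °C
Reagents that add atoms: none
Why: Zinc insertion into the primary iodide tolerates the ester, and Negishi coupling of alkylzinc halides with hindered cyclohexenyl triflates of the 2,6,6-trimethylcyclohexenyl type is established with bulky biarylphosphines on zerovalent palladium; the ketone is inert to the zinc reagent and no stereocentre is formed.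

Step 6
Reactants: 12 methyl (13S)-6-oxo-5β-labda-2,8-dien-15-oate
Product: 13 methyl (13S)-6-oxo-5β-labd-8-en-15-oate
Conditions: H2 (1 atm), RhCl(PPh3)3 (5 mol%), benzene/EtOH, rt
Reagents that add atoms: none
Why: RhCl(PPh3)3 should hydrogenate the cis-disubstituted C2=C3 alkene and leave the tetrasubstituted C8=C9 alkene, the ketone and the ester untouched (chemoselective homogeneous hydrogenation); no stereocentre is formed.

Step 7
Reactants: 13 methyl (13S)-6-oxo-5β-labd-8-en-15-oate
Product: 15 methyl (13S)-7α,8α-epoxy-6-oxolabdan-15-oate, via conjugated enone 14 (not isolated)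
Conditions: NaOMe (0.5 equiv), MeOH, argon, 0 °C → rt; then t-BuOOH (5.5 M in decane), 0 °C → rt
Reagents that add atoms: tert-butyl hydroperoxide, CC(C)(C)OO
Why: Methoxide should move the alkene into conjugation by protonating the dienolate at C9 on the α face (axial, anti to the C10 methyl, giving 9α-H) and should invert C5 through the C5=C6 enolate to the trans-fused ketone (α-face protonation, and the trans-decalone is expected to be the stable isomer); the hydroperoxide anion then adds to C8 from the α face opposite the axial C10 methyl and closes the 7α,8α-epoxide (Weitz–Scheffer epoxidation).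

Step 8
Reactants: 15 methyl (13S)-7α,8α-epoxy-6-oxolabdan-15-oate
Product: 17 methyl (13S)-6β,8α-dihydroxylabdan-15-oate, via 8α-hydroxy ketone 16 (not isolated)
Conditions: SmI2 (2.5 equiv), THF/MeOH, −90 °C; then NaBH4, −78 → 0 °C
Reagents that add atoms: none
Why: Electron transfer from SmI2 to the ketone cleaves the C7–O bond α to the carbonyl and leaves the C8–O bond, so the tertiary 8α-alcohol keeps the configuration set in step 7 (reductive opening of an α,β-epoxy ketone); the aldol is reduced before it can dehydrate, with hydride attacking C6 from the α face because the β face is blocked by the axial methyls on C4, C8 and C10, which gives the axial 6β-alcohol.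

Step 9
Reactants: 17 methyl (13S)-6β,8α-dihydroxylabdan-15-oate
Product: 18 methyl (13S)-6β-acetoxy-8α-hydroxylabdan-15-oate
Conditions: Ac2O, 4-(dimethylamino)pyridine (cat.), pyridine, rt → 40 °C
Reagents that add atoms: acetic anhydride, CC(=O)OC(C)=O
Why: Nucleophile-catalysed acylation should take the secondary 6β-hydroxyl and leave the tertiary 8α-hydroxyl, which does not acylate under these conditions (pyridine-catalysed esterification); no stereocentre is touched.

Compound list
1 | 2,6-dimethyl-1,4-benzoquinone | CC1=CC(=O)C=C(C)C1=O | starting material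
2 | 4-methylpenta-1,3-diene | C=CC=C(C)C | starting material
3 | (4aR,8aS)-2,5,5,8a-tetramethyl-4a,5,8,8a-tetrahydronaphthalene-1,4-dione (cis-fused; 5β-H, 10β-methyl) | CC1=CC(=O)[C@@H]2C(C)(C)C=CC[C@]2(C)C1=O | intermediate
4 | lithium (4aR,8aS)-2,5,5,8a-tetramethyl-4-oxo-3,4,4a,5,8,8a-hexahydronaphthalen-1-olate (C9 enolate) | CC1=C([O-])[C@@]2(C)CC=CC(C)(C)[C@H]2C(=O)C1.[Li+] | intermediate
5 | (4aR,8aS)-2,5,5,8a-tetramethyl-4-oxo-3,4,4a,5,8,8a-hexahydronaphthalen-1-yl trifluoromethanesulfonate (C9 enol triflate, C6 ketone, cis-fused) | CC1=C(OS(=O)(=O)C(F)(F)F)[C@@]2(C)CC=CC(C)(C)[C@H]2C(=O)C1 | intermediate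
6 | (R)-5-methoxy-3-methyl-5-oxopentanoic acid (methyl hydrogen (R)-3-methylglutarate) | COC(=O)C[C@H](C)CC(=O)O | starting material
7 | (S)-5-hydroxy-3-methylpentanoic acid (present as its lithium salt) | OC(=O)C[C@@H](C)CCO | intermediate
8 | (S)-4-methyloxan-2-one | O=C1C[C@@H](C)CCO1 | intermediate
9 | trimethylsilyl (R)-5-iodo-3-methylpentanoate | C[Si](C)(C)OC(=O)C[C@@H](C)CCI | intermediate
10 | methyl (R)-5-iodo-3-methylpentanoate | COC(=O)C[C@@H](C)CCI | intermediate
11 | [(3R)-5-methoxy-3-methyl-5-oxopentyl]zinc iodide | COC(=O)C[C@@H](C)CC[Zn]I | intermediate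
12 | methyl (13S)-6-oxo-5β-labda-2,8-dien-15-oate (cis-fused, 10β-methyl) | COC(=O)C[C@@H](C)CCC1=C(C)CC(=O)[C@@H]2C(C)(C)C=CC[C@]12C | intermediate
13 | methyl (13S)-6-oxo-5β-labd-8-en-15-oate (cis-fused, ring A saturated) | COC(=O)C[C@@H](C)CCC1=C(C)CC(=O)[C@@H]2C(C)(C)CCC[C@]12C | intermediate
14 | methyl (13S)-6-oxolabd-7-en-15-oate (trans-fused; 5α-H, 9α-H) | COC(=O)C[C@@H](C)CC[C@H]1C(C)=CC(=O)[C@H]2C(C)(C)CCC[C@]12C | intermediate
15 | methyl (13S)-7α,8α-epoxy-6-oxolabdan-15-oate | COC(=O)C[C@@H](C)CC[C@H]1[C@]3(C)O[C@@H]3C(=O)[C@H]2C(C)(C)CCC[C@]12C | intermediate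
16 | methyl (13S)-8α-hydroxy-6-oxolabdan-15-oate | COC(=O)C[C@@H](C)CC[C@H]1[C@](C)(O)CC(=O)[C@H]2C(C)(C)CCC[C@]12C | intermediate
17 | methyl (13S)-6β,8α-dihydroxylabdan-15-oate | COC(=O)C[C@@H](C)CC[C@H]1[C@](C)(O)C[C@@H](O)[C@H]2C(C)(C)CCC[C@]12C | intermediate
18 | methyl (13S)-6β-acetoxy-8α-hydroxylabdan-15-oate = methyl (3S)-5-[(1R,2R,4R,4aS,8aS)-4-acetoxy-2-hydroxy-2,5,5,8a-tetramethyldecahydronaphthalen-1-yl]-3-methylpentanoate | COC(=O)C[C@@H](C)CC[C@@H]1[C@@]2(C)CCCC(C)(C)[C@@H]2[C@H](OC(C)=O)C[C@@]1(C)O | target

Total step count: 9. Longest linear sequence: 7 steps (steps 1, 2, 5, 6, 7, 8, 9; the branch through steps 3 and 4 is of equal length).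

Steps most likely to fail

Step 1. The diene may oligomerise under the strong acid. The reaction may also stop after the first C1–C10 bond, because the s-cis conformer of a diene with a Z-methyl group is poorly populated; ring closure at the quaternary terminus would then lose to proton loss or four-ring closure. The fallback brings in the four ring A carbons as an oxygen-activated diene and removes the oxygen afterwards. It sets out from 1: mesityl oxide is enolised on its methyl ketone side (LiN(i-Pr)2, i-Pr3SiOTf, THF, −78 °C) to 4-methyl-2-(triisopropylsilyloxy)penta-1,3-diene F1. Its enol ether carbon C1 is far more nucleophilic, and under the catalyst of step 1 it should add to 1 by cycloaddition or by Mukaiyama–Michael addition followed by Michael closure, forming the same two bonds in the same order. This would give (4aR,8aS)-2,5,5,8a-tetramethyl-7-(triisopropylsilyloxy)-4a,5,8,8a-tetrahydronaphthalene-1,4-dione F2. CsF and PhNTf2 in dimethoxyethane would convert it into (4aR,8aS)-2,5,5,8a-tetramethyl-7-(trifluoromethanesulfonyloxy)-4a,5,8,8a-tetrahydronaphthalene-1,4-dione F3, and reduction of the enol triflate (Pd(OAc)2, PPh3, HCO2H, n-Bu3N, DMF) leaves the C2=C3 alkene. The fallback comes back to the route at 3.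

Step 7. Three equilibria (alkene position, C5, C9) must all settle on one isomer before a slow attack of the peroxide anion on a fully substituted β-carbon; incomplete inversion at C5, loss of face control at C9 under prolonged base, or sluggish epoxidation would each erode the outcome. The fallback separates the events and replaces the oxygen nucleophile by a copper–boryl one. It sets out from 13: short treatment with NaOMe in MeOH and isolation gives 14; conjugate borylation (CuCl, NaOt-Bu, 1,2-bis(diphenylphosphino)benzene, bis(pinacolato)diboron, MeOH, THF) should deliver boron to C8 from the α face and give methyl (13S)-6-oxo-8α-(4,4,5,5-tetramethyl-1,3,2-dioxaborolan-2-yl)labdan-15-oate F4. Oxidation with retention (NaBO3·4H2O, THF/H2O) gives 16, where the fallback comes back to the route; 16 is reduced to 17 with NaBH4 as in step 8.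

Step 2. The borohydride may attack the less hindered C6 carbonyl directly, or the C9 enolate may exchange a proton with the C7 methylene before it is trapped, either of which loses the regiochemistry of the triflate. The fallback avoids a free enolate and a nucleophilic hydride. It sets out from 3: copper hydride conjugate reduction ([(Ph3P)CuH]6 (5 mol%), PhMe2SiH, toluene, rt) transfers hydride to the unsubstituted C7 and should give the silyl enol ether (4aR,8aS)-1-[dimethyl(phenyl)silyloxy]-2,5,5,8a-tetramethyl-4a,5,8,8a-tetrahydronaphthalen-4(3H)-one F5. CsF and PhNTf2 in dimethoxyethane exchange silicon for the triflyl group, and the fallback comes back to the route at 5.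

Further compounds
F1 | step 1 | 4-methyl-2-(triisopropylsilyloxy)penta-1,3-diene | C=C(O[Si](C(C)C)(C(C)C)C(C)C)C=C(C)C
F2 | step 1 | (4aR,8aS)-2,5,5,8a-tetramethyl-7-(triisopropylsilyloxy)-4a,5,8,8a-tetrahydronaphthalene-1,4-dione | CC1=CC(=O)[C@@H]2C(C)(C)C=C(O[Si](C(C)C)(C(C)C)C(C)C)C[C@]2(C)C1=O
F3 | step 1 | (4aR,8aS)-2,5,5,8a-tetramethyl-7-(trifluoromethanesulfonyloxy)-4a,5,8,8a-tetrahydronaphthalene-1,4-dione | CC1=CC(=O)[C@@H]2C(C)(C)C=C(OS(=O)(=O)C(F)(F)F)C[C@]2(C)C1=O
F4 | step 7 | methyl (13S)-6-oxo-8α-(4,4,5,5-tetramethyl-1,3,2-dioxaborolan-2-yl)labdan-15-oate | COC(=O)C[C@@H](C)CC[C@H]1[C@](C)(B3OC(C)(C)C(C)(C)O3)CC(=O)[C@H]2C(C)(C)CCC[C@]12C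
F5 | step 2 | (4aR,8aS)-1-[dimethyl(phenyl)silyloxy]-2,5,5,8a-tetramethyl-4a,5,8,8a-tetrahydronaphthalen-4(3H)-one | CC1=C(O[Si](C)(C)c3ccccc3)[C@@]2(C)CC=CC(C)(C)[C@H]2C(=O)C1
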